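Time first: I drew trapped intermediate as a straight line in time, up to the ceiling that the charged capture agent allows. I wanted the moment the two meet.

| flask | starting material | capture agent | remark | time |
|---|---|---|---|---|
| south | 0.091 M | 0.039 M | run made earlier |  |
| north-east | 0.091 M | 0.052 M | run made earlier |  |
| south-east | 0.15 M | 0.0273 M | run made earlier |  |
| amber | 0.40 M | 0.0400 M |  | 120 min |
| blue | 0.091 M | 0.0273 M |  | 30 min |

| run | time / min | target / % | trapped intermediate / % |
|---|---|---|---|
| south | 2.50 | 2.0 | 0 |
| south | 6.00 | 10.0 | 1.4 |
| south | 12.0 | 22.6 | 4.7 |
| south | 30.0 | 47.5 | 9.2 |
| north-east | 8.00 | 15.6 | 2.2 |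
| north-east | 15.0 | 28.9 | 9.2 |
| north-east | 25.0 | 45.1 | 12.9 |
| north-east | 30.0 | 47.2 | 12.7 |
| south-east | 8.00 | 15.8 | 0 |
| south-east | 15.0 | 29.2 | 3.8 |
| south-east | 25.0 | 43.1 | 5.2 |
| south-east | 30.0 | 47.6 | 7.6 |

(standard deviation of a reading: 1 percentage point)

* which of the two ends with the higher share of target in all that became target or trapped intermediate ("neither" if they lie within 2 percentage points) (amber / blue / neither)
* share of target in all that became target or trapped intermediate, amber
* share of target in all that became target or trapped intermediate, blue

- the earlier runs were read with a standard deviation of 1 percentage point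
- steps that have been proposed: capture agent + intermediate B -> trapped intermediate; starting material -> intermediate B; intermediate B <-> intermediate C; intermediate A <-> target; starting material -> intermediate A

**The neighbour.** Blue looks nearly like south-east, with the same [capture agent] of 0.0273 M and the same reading time, 30 min. Their [starting material] differs, 0.091 M against 0.15 M. At that time target read 47.5 %, 47.2 % and 47.6 % in south, north-east and south-east. Trapped intermediate read 9.2 %, 12.7 % and 7.6 %, so it followed [capture agent], not [starting material]. Dividing each reading by [capture agent] and time, I averaged a trapping coefficient, g = 0.0843 M⁻¹ min⁻¹.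

**The crossing.** Each trapped intermediate takes one capture agent, so its percentage has a ceiling, [capture agent]/[starting material]. The straight line g[capture agent]t meets that ceiling at 1/(g[starting material]), and [capture agent] cancels. This crossing time is 130 min for blue and 29.7 min for amber. Blue is read earlier than its crossing, so time controls it, and I reckoned 6.90 % trapped. Amber is read later than its crossing, so capture agent is the limiting reagent, and I reckoned the ceiling, 10.0 %.

**My shares.** For blue I took south-east's target, which gave 87.3 %. For amber, the shrinking gain in south-east's target pointed to a plateau near 78.9 %, which gave 88.8 %. My shares were 88.8 % and 87.3 %, with a margin of 2 percentage points, so I said neither.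

The forecast also said neither, with amber at 87.5 % (84.5 % to 90 %) and blue at 87 % (84.5 % to 89 %); for amber it held that capture agent “should be nearly used up” and took target near 67 %, against my 78.9 %.

**The result.** The answer is neither: amber 85.9 %, blue 85.6 %. Amber kept 0.73 % of its capture agent at its end, with 9.93 % trapped. Already at 60.0 min, past its crossing of 29.7 min, amber held 9.26 % trapped. Moved one at a time, up or down by one common factor, blue's settings shifted its share by at most: capture agent (3.1 points), then time (1.3 points), then starting material (0.49 points); the margin is 2 points.

    capture agent + intermediate B → trapped intermediate (k = 0.390 M⁻¹ min⁻¹)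
    starting material → intermediate B (k = 0.120 min⁻¹)
    intermediate B ⇌ intermediate C (K = 0.290, k = 0.00170 min⁻¹)
    intermediate A ⇌ target (K = 30.0, k = 0.0560 min⁻¹)
    starting material → intermediate A (k = 0.200 min⁻¹)

**Second flask.** Blue read at 12 min lies before its crossing. The line gives 2.76 % trapped, and with south's target of 22.6 % a share of 89.1 %. The flask gives 3.19 % trapped and a share of 88.2 %.

The numbers in the tables come from a simulation for an exercise, and the scatter is random.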